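## Retrosynthetic overview

- The β-hydroxy ketone is hidden in a β-keto-δ-lactone, (6R)-3-vanillyl-6-(arylethyl)-4-hydroxy-5,6-dihydro-2-pyranone; hydrolysis, loss of the lactone carbonyl as CO2 and O-debenzylation release the target.
- That lactone comes from enantioselective hydrogenation of the C5=C6 bond of the flat 3,6-disubstituted 4-hydroxy-2-pyrone; this dearomatisation creates the only stereocentre.
- The pyrone comes from triacetic acid lactone by C3 reductive benzylation with vanillin and 6-methyl (C7) benzylation with 3,4-bis(benzyloxy)benzyl chloride.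
- No ring is built: the purchased pyrone ring supplies C2–C5 of the heptanone from its C3–C6, and its C2 leaves as CO2.

Assumption: 3,4-bis(benzyloxy)benzyl chloride is bought, and the (S)-diphosphine is taken to give the 6R lactone; the sense is checked on the first run and the mirror-image ligand used if it is opposite.

## Route

Step 1
Reactants: 1 4-hydroxy-6-methyl-2H-pyran-2-one (triacetic acid lactone, 1.2 equiv); 2 3,4-bis(benzyloxy)benzyl chloride
Product: 4 6-[2-(3,4-bis(benzyloxy)phenyl)ethyl]-4-hydroxy-2H-pyran-2-one, via O,C-dilithio dianion 3 (not isolated)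
Conditions: LDA (2.5 equiv), THF–DMPU, −78 °C; then 2, Bu4NI (5 mol%), −78 → 0 °C; 1 M HCl
Reagents that add atoms: none
Why: LDA removes the 4-OH proton and then the vinylogous 6-CH3 proton, and dianion 3 reacts at its least stabilised carbanion site (C7) with the benzylic chloride by SN2 (lateral γ-alkylation of a vinylogous acid dianion), the slight excess of 1 limiting double alkylation.

Step 2
Reactants: 4 6-[2-(3,4-bis(benzyloxy)phenyl)ethyl]-4-hydroxy-2H-pyran-2-one; 5 vanillin (4-hydroxy-3-methoxybenzaldehyde)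
Product: 7 6-[2-(3,4-bis(benzyloxy)phenyl)ethyl]-4-hydroxy-3-(4-hydroxy-3-methoxybenzyl)-2H-pyran-2-one, via Knoevenagel arylidene dione 6 (not isolated)
Conditions: L-proline (20 mol%), Hantzsch ester (1.1 equiv), EtOH, 40 °C
Reagents that add atoms: none
Why: Proline-catalysed Knoevenagel condensation at the nucleophilic C3 of the 4-hydroxy-2-pyrone gives arylidene dione 6, which is reduced in situ by conjugate hydride transfer from the Hantzsch ester before a second pyrone can add (three-component organocatalytic reductive alkylation); the free phenol and benzyl ethers are inert.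

Step 3
Reactants: 7 6-[2-(3,4-bis(benzyloxy)phenyl)ethyl]-4-hydroxy-3-(4-hydroxy-3-methoxybenzyl)-2H-pyran-2-one
Product: 8 (6R)-6-[2-(3,4-bis(benzyloxy)phenyl)ethyl]-4-hydroxy-3-(4-hydroxy-3-methoxybenzyl)-5,6-dihydro-2H-pyran-2-one
Conditions: [Ru(OAc)2((S)-MeO-BIPHEP)] (1 mol%), HBF4·OEt2 (2 mol%), H2 (60 bar), MeOH–CH2Cl2, 50 °C
Reagents that add atoms: none
Why: The cationic Ru(II)–atropisomeric diphosphine catalyst binds the pyrone as a chelating vinylogous β-keto ester and adds H2 to one face of the trisubstituted C5=C6 bond only (asymmetric hydrogenation of a 3,6-disubstituted 4-hydroxy-2-pyrone), which dearomatises the ring and sets the single stereocentre as 6R, while the acid-stabilised tetrasubstituted C3=C4 enol, the benzyl ethers and the arenes are not reduced.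

Step 4
Reactants: 8 (6R)-6-[2-(3,4-bis(benzyloxy)phenyl)ethyl]-4-hydroxy-3-(4-hydroxy-3-methoxybenzyl)-5,6-dihydro-2H-pyran-2-one
Product: 11 (5R)-7-(3,4-dihydroxyphenyl)-5-hydroxy-1-(4-hydroxy-3-methoxyphenyl)heptan-3-one, via β-keto acid 9 (not isolated), via dibenzyl ketol 10 (not isolated)
Conditions: 1,4-dioxane–H2O (3:1), AcOH/NaOAc (pH 4.5), 85 °C, Ar; then cool, 10% Pd/C, H2 (1 atm), rt
Reagents that add atoms: none
Why: Water opens the keto tautomer of the β-keto-δ-lactone by acyl–oxygen cleavage, so the C–O bond at the stereocentre is untouched, and β-keto acid 9 loses CO2 irreversibly through the cyclic six-membered transition state (ketonic hydrolysis–decarboxylation of a cyclic β-keto ester) at a pH where gingerol-type ketols resist dehydration and retro-aldol, after which Pd-catalysed hydrogenolysis removes both benzyl ethers from 10 without affecting the aliphatic ketone or the non-benzylic alcohol.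

## Compound list

1 | 4-hydroxy-6-methyl-2H-pyran-2-one (triacetic acid lactone) | Cc1cc(O)cc(=O)o1 | starting material
2 | 3,4-bis(benzyloxy)benzyl chloride | ClCc1ccc(OCc2ccccc2)c(OCc2ccccc2)c1 | starting material
3 | O,C-dilithio dianion of 1 (lithium 6-(lithiomethyl)-2-oxo-2H-pyran-4-olate) | [Li+].[Li+].[CH2-]c1cc([O-])cc(=O)o1 | intermediate
4 | 6-[2-(3,4-bis(benzyloxy)phenyl)ethyl]-4-hydroxy-2H-pyran-2-one | O=c1cc(O)cc(CCc2ccc(OCc3ccccc3)c(OCc3ccccc3)c2)o1 | intermediate
5 | vanillin (4-hydroxy-3-methoxybenzaldehyde) | COc1cc(C=O)ccc1O | starting material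
6 | 6-[2-(3,4-bis(benzyloxy)phenyl)ethyl]-3-(4-hydroxy-3-methoxybenzylidene)-2H-pyran-2,4(3H)-dione (E/Z mixture) | COc1cc(C=C2C(=O)C=C(CCc3ccc(OCc4ccccc4)c(OCc4ccccc4)c3)OC2=O)ccc1O | intermediate
7 | 6-[2-(3,4-bis(benzyloxy)phenyl)ethyl]-4-hydroxy-3-(4-hydroxy-3-methoxybenzyl)-2H-pyran-2-one | COc1cc(Cc2c(O)cc(CCc3ccc(OCc4ccccc4)c(OCc4ccccc4)c3)oc2=O)ccc1O | intermediate
8 | (6R)-6-[2-(3,4-bis(benzyloxy)phenyl)ethyl]-4-hydroxy-3-(4-hydroxy-3-methoxybenzyl)-5,6-dihydro-2H-pyran-2-one | COc1cc(CC2=C(O)C[C@@H](CCc3ccc(OCc4ccccc4)c(OCc4ccccc4)c3)OC2=O)ccc1O | intermediate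
9 | (5R)-7-[3,4-bis(benzyloxy)phenyl]-5-hydroxy-2-(4-hydroxy-3-methoxybenzyl)-3-oxoheptanoic acid (C2 epimer mixture) | COc1cc(CC(C(=O)O)C(=O)C[C@H](O)CCc2ccc(OCc3ccccc3)c(OCc3ccccc3)c2)ccc1O | intermediate
10 | (5R)-7-[3,4-bis(benzyloxy)phenyl]-5-hydroxy-1-(4-hydroxy-3-methoxyphenyl)heptan-3-one | COc1cc(CCC(=O)C[C@H](O)CCc2ccc(OCc3ccccc3)c(OCc3ccccc3)c2)ccc1O | intermediate
11 | (5R)-7-(3,4-dihydroxyphenyl)-5-hydroxy-1-(4-hydroxy-3-methoxyphenyl)heptan-3-one | COc1cc(CCC(=O)C[C@H](O)CCc2ccc(O)c(O)c2)ccc1O | target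

## Step count and risks

Total step count: 4.
Longest linear sequence: 4 steps (1 → 4 → 7 → 8 → 11).

Most likely to fail, in decreasing order:

**Step 4 (hydrolytic decarboxylation).** The neutral lactone may simply persist, or on forcing may open by β-elimination of the carboxylate to the enone, which destroys the stereocentre and is then hydrogenated to the 5-deoxy ketone. The fallback sets out from 8 and comes back at 11. Lactone 8 is condensed with hydroxylamine (NH2OH·HCl, NaOAc, EtOH–H2O, 50 °C). Oximation at C4 followed by O-acylation by the lactone carbonyl opens the δ-lactone under near-neutral conditions and frees the carbinol without touching its C–O bond. This gives 3-[(2R)-4-(3,4-bis(benzyloxy)phenyl)-2-hydroxybutyl]-4-(4-hydroxy-3-methoxybenzyl)isoxazol-5(2H)-one F1. Hydrogenation of the isoxazolone F1 (H2, Pd/C, MeOH–H2O–AcOH, rt) cleaves the N–O bond; the carboxyl group is lost as CO2, the remaining C=N is hydrolysed to the ketone, and the benzyl ethers fall off in the same operation, giving 11 directly.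

**Step 3 (asymmetric pyrone hydrogenation).** The ee or the sense of induction may be poor on this aryl-rich substrate. The fallback sets out from 7 and comes back at 8, replacing asymmetric catalysis by classical resolution of the vinylogous acid. Pyrone 7 is hydrogenated without a chiral ligand over ethylenediamine-poisoned Pd/C (H2 1 atm, THF, rt; benzyl ethers are spared) to the racemic 6-[2-(3,4-bis(benzyloxy)phenyl)ethyl]-4-hydroxy-3-(4-hydroxy-3-methoxybenzyl)-5,6-dihydro-2H-pyran-2-one F2. The racemic lactone F2 (enol pKa about 5) is crystallised with 1-phenylethylamine from EtOAc–iPrOH to give the 1-phenylethylammonium salt of the 6R lactone F3; the amine enantiomer is chosen by screening so that F3 is the less soluble salt. Acidification of the salt F3 (1 M HCl) returns 8.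

**Step 1 (dianion alkylation).** Yields may be low through O-alkylation, C3/C5 alkylation or double alkylation, or through sluggish reaction of the chloride. The fallback sets out from 2 and comes back at 4, building the pyrone ring instead of functionalising it. Chloride 2 alkylates the terminal carbon of doubly deprotonated acetylacetone (LDA 2.1 equiv, THF, 0 °C) to give 6-[3,4-bis(benzyloxy)phenyl]hexane-2,4-dione F4. A second double deprotonation of the dione F4 (LDA, THF, −78 °C; the methyl terminus reacts) followed by CO2 gives 7-[3,4-bis(benzyloxy)phenyl]-3,5-dioxoheptanoic acid F5. Cyclodehydration of the dioxo acid F5 (TFAA, CH2Cl2, 0 °C → rt) closes the 4-hydroxy-2-pyrone 4.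

## Further compounds

F1 | step 4 | 3-[(2R)-4-(3,4-bis(benzyloxy)phenyl)-2-hydroxybutyl]-4-(4-hydroxy-3-methoxybenzyl)isoxazol-5(2H)-one | COc1cc(CC2=C(C[C@H](O)CCc3ccc(OCc4ccccc4)c(OCc4ccccc4)c3)NOC2=O)ccc1O
F2 | step 3 | racemic 6-[2-(3,4-bis(benzyloxy)phenyl)ethyl]-4-hydroxy-3-(4-hydroxy-3-methoxybenzyl)-5,6-dihydro-2H-pyran-2-one | COc1cc(CC2=C(O)CC(CCc3ccc(OCc4ccccc4)c(OCc4ccccc4)c3)OC2=O)ccc1O
F3 | step 3 | 1-phenylethylammonium salt of the 6R lactone (4-olate; one amine enantiomer, its stereocentre left unspecified in the SMILES) | COc1cc(CC2=C([O-])C[C@@H](CCc3ccc(OCc4ccccc4)c(OCc4ccccc4)c3)OC2=O)ccc1O.CC([NH3+])c1ccccc1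
F4 | step 1 | 6-[3,4-bis(benzyloxy)phenyl]hexane-2,4-dione | CC(=O)CC(=O)CCc1ccc(OCc2ccccc2)c(OCc2ccccc2)c1
F5 | step 1 | 7-[3,4-bis(benzyloxy)phenyl]-3,5-dioxoheptanoic acid | OC(=O)CC(=O)CC(=O)CCc1ccc(OCc2ccccc2)c(OCc2ccccc2)c1
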